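**Retrosynthetic overview**

1. Cyclopentane numbering: C1 (quaternary; aryl, CH3), C2 (CH–CH3), C3 (=CHBr), C4, C5. The strategy rests on one feature: the phenol oxygen, the two arene carbons between it and C1, then C1, C2 and the carbon of the C2 methyl group are six atoms in a row, and that methyl is cis to the aryl group. These six atoms can therefore be closed to a cis-fused pyran (a chroman), which is cut at O–CH2 at the end.
2. Endgame: target ⇐ para-bromination ⇐ radical C–Br reduction ⇐ BBr3 opening of the pyran ⇐ Wittig bromomethylenation of the C3 ketone ⇐ hydrogenation of a tricyclic vinylogous ester.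
3. Key disconnection: C1–C2 and aryl O–C (the future C2 methyl carbon) in one operation. An ortho-hydroxybenzylic tertiary carbinol is ionised by a chiral phosphoric acid to an ortho-quinone methide, which is trapped by a tethered enaminone. The cyclopentane closes first, then the pyran.
4. Precursor: enaminone ⇐ N-methylaniline + hydroxy ynone ⇐ lithium acetylide + γ-lactone ⇐ ortho-lithiated 2-bromo-5-methylphenol + ethyl levulinate. No acid is used once the carbinol exists.
5. Ring order: arene (bought) → γ-lactone (temporary, opened in step 2) → cyclopentane and pyran (step 4) → pyran opened (step 7).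

Key step: step 4

Remark on the chemistry: the amine of the enaminone is only a leaving group, and N-methylaniline is chosen because, once set free, it is too weakly basic to neutralise the phosphoric acid. The carbinol centre of the lactone, ynone and enaminone is left racemic because it becomes planar in the key step. The antipode of the acid that gives the (S) product is assumed to be (R) and is fixed by the first run.

**Route**

Step 1
Reactants: 1 2-bromo-5-methylphenol; 2 ethyl 4-oxopentanoate
Product: 5 rac-5-(2-hydroxy-4-methylphenyl)-5-methyloxolan-2-one, via aryllithium 3 (not isolated), via lithium alkoxide ester 4 (not isolated)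
Conditions: n-BuLi (2.2 equiv), Et2O, 0 °C → rt, 2 h; then 2 (1.2 equiv), −78 °C → rt; aq. NH4Cl
Reagents that add atoms: ethyl 4-oxopentanoate 2, CCOC(=O)CCC(C)=O
Why: Bromine–lithium exchange on the lithium phenoxide gives the ortho-lithiated phenoxide 3, which adds to the ketone carbonyl of 2 faster than to the ester, and the tertiary alkoxide 4 then lactonises by intramolecular acyl substitution with loss of ethoxide (aryllithium 1,2-addition followed by lactonisation); the carbinol centre forms racemic, which is harmless because it becomes planar in step 4.

Step 2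
Reactants: 5 rac-5-(2-hydroxy-4-methylphenyl)-5-methyloxolan-2-one; 6 acetylene
Product: 7 rac-6-hydroxy-6-(2-hydroxy-4-methylphenyl)hept-1-yn-3-one (open form, in equilibrium with its five-membered lactol; used crude)
Conditions: HC≡CH (excess), n-BuLi (3.5 equiv), THF, −78 °C; then 5, −78 °C, 2 h; AcOH in THF at −78 °C, then pH 7 buffer
Reagents that add atoms: acetylene 6, C#C
Why: Acyl substitution of a lactone by an alkynyllithium: the first equivalent of lithium acetylide only deprotonates the phenol, a further one adds to the lactone carbonyl, and the lithium hemiketal alkoxide persists at −78 °C, so a second addition is avoided and the hydroxy ynone is released only on the cold quench; neutral work-up and direct use avoid acid, which would ionise the benzylic carbinol or close a bicyclic ketal with the phenol.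

Step 3
Reactants: 7 rac-6-hydroxy-6-(2-hydroxy-4-methylphenyl)hept-1-yn-3-one; 8 N-methylaniline
Product: 9 rac-(E)-6-hydroxy-6-(2-hydroxy-4-methylphenyl)-1-[methyl(phenyl)amino]hept-1-en-3-one
Conditions: PhNHMe (1.3 equiv), MeOH, 0 °C → rt; chromatography on base-washed silica
Reagents that add atoms: N-methylaniline 8, CNc1ccccc1
Why: Aza-Michael addition of the secondary amine to the terminal ynone, which drains the lactol through its open form and gives the conjugated (E)-enaminone as the thermodynamic isomer of a tertiary vinylogous amide; the medium is neutral, so the acid-labile ortho-hydroxybenzylic carbinol survives.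

Step 4
Reactants: 9 rac-(E)-6-hydroxy-6-(2-hydroxy-4-methylphenyl)-1-[methyl(phenyl)amino]hept-1-en-3-one
Product: 12 (S)-7,9b-dimethyl-1,2-dihydrocyclopenta[c]chromen-3(9bH)-one, via ortho-quinone methide 10 (not isolated), via cyclic aminal 11 (not isolated)
Conditions: (R)-3,3'-bis(2,4,6-triisopropylphenyl)-1,1'-binaphthyl-2,2'-diyl hydrogen phosphate (10 mol%), 5 Å molecular sieves, toluene (0.02 M), 0 °C → rt
Reagents that add atoms: none
Why: Proposed new method: the phosphoric acid protonates the tertiary benzylic hydroxyl of 9, water leaves, and the phosphate stays hydrogen-bonded to the carbonyl oxygen of ortho-quinone methide 10 (equivalently an ion-paired ortho-hydroxybenzyl cation), whose methide carbon is attacked by the nucleophilic alpha carbon of the tethered enaminone; the phenol oxygen then adds to the resulting iminium carbon to give aminal 11, and loss of N-methylaniline leaves vinylogous ester 12. The closest known reaction type is the intermolecular phosphoric-acid-catalysed [4+2] annulation of ortho-quinone methides from ortho-hydroxybenzyl alcohols with enaminones or 1,3-dicarbonyls to 4H-chromenes; new here are the intramolecular mode and a methide carbon bearing two alkyl groups, which creates a quaternary centre. The cyclopentanone closes 5-exo-trig at the methide carbon and the pyran closes 6-exo-trig at the iminium carbon. The single new stereocentre C9b is set in the C–C bond formation by the chiral phosphate, which shields one face of the planar methide carbon; the E and Z forms of 10 interconvert through the carbinol and the cation, so the selection is made under Curtin–Hammett conditions. The step needs C-alkylation over O-alkylation of the enaminone and over proton loss to the 2-alkenylphenol; both side paths are reversible under the acid and return through 10, whereas the C–C bond is not, and the three-atom tether allows only the five-membered ring. The N-methylaniline set free is too weakly basic to take the proton from the phosphoric acid, so the catalyst keeps turning over, and the sieves remove the water.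

Step 5
Reactants: 12 (S)-7,9b-dimethyl-1,2-dihydrocyclopenta[c]chromen-3(9bH)-one
Product: 13 (3aS,9bR)-7,9b-dimethyl-1,3a,4,9b-tetrahydrocyclopenta[c]chromen-3(2H)-one (cis-fused)
Conditions: H2 (1 atm), Pd/C (10% Pd on carbon), EtOAc, rt
Reagents that add atoms: none
Why: Heterogeneous catalytic hydrogenation of the enone C=C: hydrogen is delivered to C3a on the face that carries the angular methyl group, as in related hydrindenones, which gives the cis ring fusion (3aS), and this is also the thermodynamic epimer of a centre that can still enolise.

Step 6
Reactants: 13 (3aS,9bR)-7,9b-dimethyl-1,3a,4,9b-tetrahydrocyclopenta[c]chromen-3(2H)-one; 14 (bromomethyl)triphenylphosphonium bromide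
Product: 15 (3E,3aR,9bR)-3-(bromomethylidene)-7,9b-dimethyl-1,2,3,3a,4,9b-hexahydrocyclopenta[c]chromene
Conditions: 14 (3.0 equiv), KOt-Bu (2.8 equiv), THF, −78 °C, 30 min; then 13, −78 → 0 °C
Reagents that add atoms: (bromomethyl)triphenylphosphonium bromide 14, BrC[P+](c1ccccc1)(c1ccccc1)c1ccccc1.[Br-]
Why: Wittig bromomethylenation with the ylide made at −78 °C: the bromine is expected on the side of the unsubstituted C2 methylene, away from the substituted C3a–C9b flank, which is the E isomer, and the low temperature with a slight deficit of base limits enolisation of the β-aryloxy ketone and the retro-oxa-Michael ring opening that would follow; any Z isomer is removed by chromatography.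

Step 7
Reactants: 15 (3E,3aR,9bR)-3-(bromomethylidene)-7,9b-dimethyl-1,2,3,3a,4,9b-hexahydrocyclopenta[c]chromene
Product: 17 2-[(1R,2R,3E)-3-(bromomethylidene)-2-(bromomethyl)-1-methylcyclopentyl]-5-methylphenol, via aryloxydibromoborane 16 (not isolated)
Conditions: BBr3 (1.5 equiv), CH2Cl2, −78 → 0 °C; ice-water quench, no base; used crude
Reagents that add atoms: boron tribromide, BrB(Br)Br
Why: Lewis-acid ether cleavage: BBr3 binds the chroman oxygen and bromide opens the ring by SN2 attack at the primary O–CH2 carbon (the aryl–O bond cannot be attacked), which frees the phenol on hydrolysis of 16 and leaves C2 and the electron-poor bromoalkene untouched; the acidic, base-free work-up keeps the phenol from closing back onto the bromide.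

Step 8
Reactants: 17 2-[(1R,2R,3E)-3-(bromomethylidene)-2-(bromomethyl)-1-methylcyclopentyl]-5-methylphenol
Product: 18 2-[(1R,2R,3E)-3-(bromomethylidene)-1,2-dimethylcyclopentyl]-5-methylphenol
Conditions: n-Bu3SnH (1.1 equiv), AIBN (0.1 equiv), benzene (0.3 M), 80 °C
Reagents that add atoms: none
Why: Radical chain dehalogenation with tin hydride: the tin radical abstracts bromine from the primary alkyl bromide much faster than from the vinyl bromide, and the alkyl radical is quenched by the concentrated tin hydride before it can add to the neighbouring double bond, while the neutral medium avoids the phenoxide that a basic hydride reagent would form and that would re-close the pyran by 6-exo-tet displacement.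

Step 9
Reactants: 18 2-[(1R,2R,3E)-3-(bromomethylidene)-1,2-dimethylcyclopentyl]-5-methylphenol
Product: 19 4-bromo-2-[(1R,2R,3E)-3-(bromomethylidene)-1,2-dimethylcyclopentyl]-5-methylphenol
Conditions: N-bromosuccinimide (1.0 equiv), MeCN, −20 → 0 °C, dark
Reagents that add atoms: N-bromosuccinimide, O=C1CCC(=O)N1Br
Why: Electrophilic aromatic bromination of a free phenol, which is far more reactive than the electron-poor bromoalkene, at the position para to the hydroxyl group (the only free ortho position is flanked by OH and CH3 and reacts more slowly), with one equivalent of reagent and no strong acid set free.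

**Compound list**

1 | 2-bromo-5-methylphenol | Cc1ccc(Br)c(O)c1 | starting material
2 | ethyl 4-oxopentanoate (ethyl levulinate) | CCOC(=O)CCC(C)=O | starting material
3 | lithium 2-lithio-5-methylphenolate | [Li]c1ccc(C)cc1O[Li] | intermediate (not isolated)
4 | dilithium salt of racemic ethyl 4-hydroxy-4-(2-hydroxy-4-methylphenyl)pentanoate | CCOC(=O)CCC(C)(O[Li])c1ccc(C)cc1O[Li] | intermediate (not isolated)
5 | rac-5-(2-hydroxy-4-methylphenyl)-5-methyloxolan-2-one | Cc1ccc(C2(C)CCC(=O)O2)c(O)c1 | intermediate
6 | acetylene | C#C | starting material
7 | rac-6-hydroxy-6-(2-hydroxy-4-methylphenyl)hept-1-yn-3-one (open form of the lactol) | Cc1ccc(C(C)(O)CCC(=O)C#C)c(O)c1 | intermediate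
8 | N-methylaniline | CNc1ccccc1 | starting material
9 | rac-(E)-6-hydroxy-6-(2-hydroxy-4-methylphenyl)-1-[methyl(phenyl)amino]hept-1-en-3-one | Cc1ccc(C(C)(O)CCC(=O)/C=C/N(C)c2ccccc2)c(O)c1 | intermediate
10 | 3-methyl-6-{(E)-7-[methyl(phenyl)amino]-5-oxohept-6-en-2-ylidene}cyclohexa-2,4-dien-1-one (ortho-quinone methide; geometry at the methide bond not fixed) | CC1=CC(=O)C(=C(C)CCC(=O)/C=C/N(C)c2ccccc2)C=C1 | intermediate (not isolated)
11 | cis-fused 7,9b-dimethyl-4-[methyl(phenyl)amino]-1,3a,4,9b-tetrahydrocyclopenta[c]chromen-3(2H)-one (quaternary carbon as in 12; aminal carbon not defined) | Cc1ccc2c(c1)OC(N(C)c3ccccc3)[C@H]1C(=O)CC[C@@]21C | intermediate (not isolated)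
12 | (S)-7,9b-dimethyl-1,2-dihydrocyclopenta[c]chromen-3(9bH)-one | Cc1ccc2c(c1)OC=C1C(=O)CC[C@@]21C | intermediate
13 | (3aS,9bR)-7,9b-dimethyl-1,3a,4,9b-tetrahydrocyclopenta[c]chromen-3(2H)-one | Cc1ccc2c(c1)OC[C@H]1C(=O)CC[C@@]21C | intermediate
14 | (bromomethyl)triphenylphosphonium bromide | BrC[P+](c1ccccc1)(c1ccccc1)c1ccccc1.[Br-] | starting material
15 | (3E,3aR,9bR)-3-(bromomethylidene)-7,9b-dimethyl-1,2,3,3a,4,9b-hexahydrocyclopenta[c]chromene | Cc1ccc2c(c1)OC[C@H]1/C(=C/Br)CC[C@@]21C | intermediate
16 | dibromo{2-[(1R,2R,3E)-3-(bromomethylidene)-2-(bromomethyl)-1-methylcyclopentyl]-5-methylphenoxy}borane | Cc1ccc([C@]2(C)CC/C(=C\Br)[C@@H]2CBr)c(OB(Br)Br)c1 | intermediate (not isolated)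
17 | 2-[(1R,2R,3E)-3-(bromomethylidene)-2-(bromomethyl)-1-methylcyclopentyl]-5-methylphenol | Cc1ccc([C@]2(C)CC/C(=C\Br)[C@@H]2CBr)c(O)c1 | intermediate
18 | 2-[(1R,2R,3E)-3-(bromomethylidene)-1,2-dimethylcyclopentyl]-5-methylphenol | Cc1ccc([C@]2(C)CC/C(=C\Br)[C@@H]2C)c(O)c1 | intermediate
19 | 4-bromo-2-[(1R,2R,3E)-3-(bromomethylidene)-1,2-dimethylcyclopentyl]-5-methylphenol | Cc1cc(O)c([C@]2(C)CC/C(=C\Br)[C@@H]2C)cc1Br | target

**Step count**

Total: 9 steps. Longest linear sequence: 9 steps (from 1).

**Steps most likely to fail**

Step 4 (Proposed new method). The ionisation may be slow and stall at the reversibly formed 2-alkenylphenol, and the acid may discriminate poorly between the two faces of a methide carbon that carries two alkyl groups, so the enantiomeric purity may be low. The fallback uses known chemistry; it sets out from 1 and rejoins the route at 13. The phenol 1 is protected with MOMCl and i-Pr2NEt as 1-bromo-2-(methoxymethoxy)-4-methylbenzene F1. Bromine–lithium exchange (n-BuLi) and Me2AlCl give dimethyl[2-(methoxymethoxy)-4-methylphenyl]aluminium F2. This adds to purchased 3-methylcyclopent-2-en-1-one in a copper-catalysed enantioselective conjugate addition (Cu(OTf)2, chiral N-heterocyclic carbene ligand, antipode chosen for the R centre). The regiospecific aluminium enolate is trapped with Me3SiOTf as (R)-trimethyl({3-[2-(methoxymethoxy)-4-methylphenyl]-3-methylcyclopent-1-en-1-yl}oxy)silane F3. Mukaiyama-type hydroxymethylation with aqueous formaldehyde and Yb(OTf)3 places the one-carbon unit on the hindered alpha carbon and gives (3R)-2-(hydroxymethyl)-3-[2-(methoxymethoxy)-4-methylphenyl]-3-methylcyclopentan-1-one F4. HCl in MeOH removes the methoxymethyl group, and the free phenol closes the pyran by dehydration and oxa-Michael addition to the cis-fused ketone 13.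

Step 6. The ylide may give an E/Z mixture, or it may act as a base, so that enolisation toward C3a and loss of the phenoxide open the pyran; the hindered ketone may also convert poorly. The fallback sets out from 13 and rejoins at 15. A boron-Wittig olefination (bis(pinacolato)borylmethane, lithium 2,2,6,6-tetramethylpiperidide, THF, −78 °C → rt) gives 2-{(E)-[(3aS,9bR)-7,9b-dimethyl-1,2,4,9b-tetrahydrocyclopenta[c]chromen-3(3aH)-ylidene]methyl}-4,4,5,5-tetramethyl-1,3,2-dioxaborolane F5, in which the bulky boryl group lies away from the substituted C3a flank. CuBr2 in MeOH/H2O then replaces boron by bromine with retention and gives 15. If the boronate forms with the other geometry, Br2 followed by NaOMe (addition and anti-elimination, inversion) leads to the same 15.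

Step 7. The SN2 opening at the β-branched O–CH2 carbon may be slow, and longer exposure to the Lewis acid may move the exocyclic double bond into the ring or let the phenol close back onto the bromide during work-up. The fallback sets out from 15 and rejoins at 18, bypassing 17. A B(C6F5)3-catalysed reduction of the alkyl aryl ether with Et3SiH (3 equiv, 5 mol% B(C6F5)3, CH2Cl2, rt) silylates the ether oxygen and delivers hydride to the O–CH2 carbon. This forms the C2 methyl group and the protected phenol in one operation, as triethyl{2-[(1R,2R,3E)-3-(bromomethylidene)-1,2-dimethylcyclopentyl]-5-methylphenoxy}silane F6. n-Bu4NF in THF then frees phenol 18; base is harmless at this point because no alkyl bromide is present.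

**Further compounds**

F1 | step 4 | 1-bromo-2-(methoxymethoxy)-4-methylbenzene | COCOc1cc(C)ccc1Br
F2 | step 4 | dimethyl[2-(methoxymethoxy)-4-methylphenyl]aluminium | COCOc1cc(C)ccc1[Al](C)C
F3 | step 4 | (R)-trimethyl({3-[2-(methoxymethoxy)-4-methylphenyl]-3-methylcyclopent-1-en-1-yl}oxy)silane | COCOc1cc(C)ccc1[C@]1(C)CCC(O[Si](C)(C)C)=C1
F4 | step 4 | (3R)-2-(hydroxymethyl)-3-[2-(methoxymethoxy)-4-methylphenyl]-3-methylcyclopentan-1-one (C2 epimers) | COCOc1cc(C)ccc1[C@]1(C)CCC(=O)C1CO
F5 | step 6 | 2-{(E)-[(3aS,9bR)-7,9b-dimethyl-1,2,4,9b-tetrahydrocyclopenta[c]chromen-3(3aH)-ylidene]methyl}-4,4,5,5-tetramethyl-1,3,2-dioxaborolane | Cc1ccc2c(c1)OC[C@H]1/C(=C/B3OC(C)(C)C(C)(C)O3)CC[C@@]21C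
F6 | step 7 | triethyl{2-[(1R,2R,3E)-3-(bromomethylidene)-1,2-dimethylcyclopentyl]-5-methylphenoxy}silane | Cc1ccc([C@]2(C)CC/C(=C\Br)[C@@H]2C)c(O[Si](CC)(CC)CC)c1
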